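**Retrosynthetic overview**
1. Numbering as in cyclohex-2-en-1-one (C1 = C=O, C2 bears the acyloxymethyl carbon C7, C4 = CH–O-tigloyl, C5 = CH–i-Pr, C6 = CH–OH; target is 4S,5R,6R with two (E)-2-methylbut-2-enoates): the C6–OH is unmasked last (PMB ether, DDQ) after double Yamaguchi tigloylation of the C4/C7 diol.
2. C7 (CH2OH on C2) comes from a Morita–Baylis–Hillman aldol of the 4,5,6-trisubstituted cyclohex-2-enone with formaldehyde.
3. The only ring is the cyclohexene, closed by RCM across C2=C3 of an octa-1,7-dien-3-ol and then oxidised at C1; the C1–C2 bond comes from vinyl Grignard addition to a C1 aldehyde.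
4. C4 is set by Evans–Saksena anti reduction of a β-hydroxy vinyl ketone; C5 and C6 are set by the key intermolecular Evans syn aldol (C5–C6 bond) between an N-isovaleryl oxazolidinone and PMBOCH2CHO.
5. The two secondary hydroxyls are told apart by PMB ether → 4-methoxybenzylidene acetal → regioselective i-Bu2AlH opening.

Assumption: the ring labels C1–C7 are used for the open-chain precursors as well.

**Route**

Step 1
Reactants: 1 (Z)-but-2-ene-1,4-diol; 2 4-methoxybenzyl chloride (two equivalents are incorporated)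
Product: 3 (Z)-1,4-bis[(4-methoxybenzyl)oxy]but-2-ene
Conditions: NaH (2.4 equiv), 2 (2.2 equiv), Bu4NI (cat.), DMF, 0 °C → rt
Reagents that add atoms: 4-methoxybenzyl chloride (the second equivalent of 2), COc1ccc(CCl)cc1
Why: Double Williamson etherification (each alkoxide displaces chloride from one molecule of the benzylic chloride by SN2 under iodide catalysis); no stereocentre is involved.

Step 2
Reactants: 3 (Z)-1,4-bis[(4-methoxybenzyl)oxy]but-2-ene
Product: 5 2-[(4-methoxybenzyl)oxy]acetaldehyde, via ozonide 4 (not isolated)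
Conditions: O3, CH2Cl2, −78 °C (stop at first blue tint); then PPh3, −78 °C → rt; use fresh
Reagents that add atoms: ozone, [O-][O+]=O
Why: Ozonolysis of the symmetrical cis-alkene followed by reductive cleavage of the ozonide with PPh3 gives two equivalents of the α-alkoxy aldehyde without over-oxidation.

Step 3
Reactants: 6 (R)-4-benzyl-1,3-oxazolidin-2-one; 7 3-methylbutanoyl chloride
Product: 9 (R)-4-benzyl-3-(3-methylbutanoyl)-1,3-oxazolidin-2-one, via N-lithio oxazolidinone 8 (not isolated)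
Conditions: n-BuLi, THF, −78 °C; then 7, −78 → 0 °C
Reagents that add atoms: none
Why: N-acylation of the lithiated oxazolidinone by addition–elimination on the acid chloride installs the auxiliary without touching its stereocentre.

Step 4
Reactants: 9 (R)-4-benzyl-3-(3-methylbutanoyl)-1,3-oxazolidin-2-one; 5 2-[(4-methoxybenzyl)oxy]acetaldehyde
Product: 12 (4R)-4-benzyl-3-[(2R,3R)-3-hydroxy-4-[(4-methoxybenzyl)oxy]-2-(propan-2-yl)butanoyl]-1,3-oxazolidin-2-one, via (Z)-boron enolate 10 (not isolated), via boron aldolate 11 (not isolated)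
Conditions: Bu2BOTf, Et3N, CH2Cl2, 0 °C; then 5, −78 → 0 °C; then pH 7 buffer, MeOH, 30% H2O2, 0 °C
Reagents that add atoms: none
Why: Evans syn aldol: the (Z)-boron enolate adds to the aldehyde through a Zimmerman–Traxler chair on the face away from the benzyl group of the dipole-minimised (R)-auxiliary, forming the C5–C6 bond and setting C5 and C6 (syn, 2R,3R in the acyl chain).

Step 5
Reactants: 12 (4R)-4-benzyl-3-[(2R,3R)-3-hydroxy-4-[(4-methoxybenzyl)oxy]-2-(propan-2-yl)butanoyl]-1,3-oxazolidin-2-one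
Product: 13 (2R,3R)-3-hydroxy-N-methoxy-4-[(4-methoxybenzyl)oxy]-N-methyl-2-(propan-2-yl)butanamide
Conditions: MeNHOMe·HCl, AlMe3, CH2Cl2, −20 → 0 °C
Reagents that add atoms: N,O-dimethylhydroxylamine hydrochloride, CNOC.Cl
Why: Weinreb transamination: the aluminium amide, held by the aluminium alkoxide of the free β-hydroxyl, attacks only the exocyclic carbonyl, so the auxiliary leaves without epimerising the α-centre.

Step 6
Reactants: 13 (2R,3R)-3-hydroxy-N-methoxy-4-[(4-methoxybenzyl)oxy]-N-methyl-2-(propan-2-yl)butanamide; 14 vinylmagnesium bromide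
Product: 15 (4R,5R)-5-hydroxy-6-[(4-methoxybenzyl)oxy]-4-(propan-2-yl)hex-1-en-3-one
Conditions: 14 (3.5 equiv), THF, −78 → 0 °C; inverse quench into cold 1 M HCl; use at once
Reagents that add atoms: none
Why: Weinreb ketone synthesis: the chelated tetrahedral adduct of the N-methoxy-N-methylamide takes up only one vinyl group, and the cold acidic quench keeps the liberated amine protonated so that it cannot add to the vinyl ketone.

Step 7
Reactants: 15 (4R,5R)-5-hydroxy-6-[(4-methoxybenzyl)oxy]-4-(propan-2-yl)hex-1-en-3-one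
Product: 16 (2R,3S,4S)-1-[(4-methoxybenzyl)oxy]-3-(propan-2-yl)hex-5-ene-2,4-diol
Conditions: Me4NBH(OAc)3, MeCN/AcOH (1:1), −30 °C
Reagents that add atoms: none
Why: Evans–Saksena hydroxyl-directed reduction: the C6 hydroxyl binds boron and delivers hydride intramolecularly through a chair transition state, giving the 1,3-anti diol (sets C4) with 1,2-selectivity on the enone.

Step 8
Reactants: 16 (2R,3S,4S)-1-[(4-methoxybenzyl)oxy]-3-(propan-2-yl)hex-5-ene-2,4-diol
Product: 17 (3S,4S)-4-[(4R)-2-(4-methoxyphenyl)-1,3-dioxolan-4-yl]-5-methylhex-1-en-3-ol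
Conditions: DDQ (1.1 equiv), 4 Å MS, CH2Cl2, 0 °C
Reagents that add atoms: none
Why: Oxidative acetalisation (Oikawa–Yonemitsu): DDQ removes the benzylic hydride and the oxocarbenium ion is trapped by the adjacent C6 hydroxyl as a five-membered dioxolane (the C4 hydroxyl would need a seven-membered ring), which differentiates the two secondary hydroxyls; the acetal carbon forms as an inconsequential epimer mixture.

Step 9
Reactants: 17 (3S,4S)-4-[(4R)-2-(4-methoxyphenyl)-1,3-dioxolan-4-yl]-5-methylhex-1-en-3-ol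
Product: 18 tert-butyl{[(3S,4R)-4-[(4R)-2-(4-methoxyphenyl)-1,3-dioxolan-4-yl]-5-methylhex-1-en-3-yl]oxy}dimethylsilane
Conditions: TBSOTf, 2,6-lutidine, CH2Cl2, −78 → 0 °C
Reagents that add atoms: tert-butyldimethylsilyl trifluoromethanesulfonate, CC(C)(C)[Si](C)(C)OS(=O)(=O)C(F)(F)F
Why: Silylation of the hindered secondary allylic C4 alcohol with the silyl triflate and a hindered base; acetal and alkene are inert at low temperature (the 4R descriptor is only a CIP priority change).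

Step 10
Reactants: 18 tert-butyl{[(3S,4R)-4-[(4R)-2-(4-methoxyphenyl)-1,3-dioxolan-4-yl]-5-methylhex-1-en-3-yl]oxy}dimethylsilane
Product: 19 (2R,3R,4S)-4-[(tert-butyldimethylsilyl)oxy]-2-[(4-methoxybenzyl)oxy]-3-(propan-2-yl)hex-5-en-1-ol
Conditions: i-Bu2AlH (3 equiv), CH2Cl2, −78 → 0 °C; aq. potassium sodium tartrate
Reagents that add atoms: none
Why: Regioselective reductive opening of the 4-methoxybenzylidene acetal: aluminium coordinates the less hindered primary oxygen, that C–O bond breaks and hydride reduces the oxocarbenium ion, leaving the PMB ether on the C6 oxygen and a free primary alcohol.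

Step 11
Reactants: 19 (2R,3R,4S)-4-[(tert-butyldimethylsilyl)oxy]-2-[(4-methoxybenzyl)oxy]-3-(propan-2-yl)hex-5-en-1-ol
Product: 20 (2R,3R,4S)-4-[(tert-butyldimethylsilyl)oxy]-2-[(4-methoxybenzyl)oxy]-3-(propan-2-yl)hex-5-enal
Conditions: TEMPO (cat.), PhI(OAc)2, CH2Cl2, rt; use crude
Reagents that add atoms: none
Why: TEMPO (oxoammonium) oxidation stops at the aldehyde and is mild enough not to epimerise the α-alkoxy centre C6.

Step 12
Reactants: 20 (2R,3R,4S)-4-[(tert-butyldimethylsilyl)oxy]-2-[(4-methoxybenzyl)oxy]-3-(propan-2-yl)hex-5-enal; 14 vinylmagnesium bromide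
Product: 21 (3RS,4R,5R,6S)-6-[(tert-butyldimethylsilyl)oxy]-4-[(4-methoxybenzyl)oxy]-5-(propan-2-yl)octa-1,7-dien-3-ol
Conditions: 14, THF, −78 °C; then H2O
Reagents that add atoms: none
Why: Grignard 1,2-addition to the aldehyde; the new carbinol C1 forms as a mixture, which does not matter because it becomes the ketone in step 14.

Step 13
Reactants: 21 (3RS,4R,5R,6S)-6-[(tert-butyldimethylsilyl)oxy]-4-[(4-methoxybenzyl)oxy]-5-(propan-2-yl)octa-1,7-dien-3-ol
Product: 22 (1RS,4S,5R,6R)-4-[(tert-butyldimethylsilyl)oxy]-6-[(4-methoxybenzyl)oxy]-5-(propan-2-yl)cyclohex-2-en-1-ol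
Conditions: second-generation Grubbs catalyst (5 mol %), CH2Cl2, 40 °C
Reagents that add atoms: none
Why: Ring-closing olefin metathesis of the 1,7-diene closes the only ring (cyclohexene, C2=C3) with loss of ethene and leaves the stereocentres untouched.

Step 14
Reactants: 22 (1RS,4S,5R,6R)-4-[(tert-butyldimethylsilyl)oxy]-6-[(4-methoxybenzyl)oxy]-5-(propan-2-yl)cyclohex-2-en-1-ol
Product: 23 (4S,5R,6R)-4-[(tert-butyldimethylsilyl)oxy]-6-[(4-methoxybenzyl)oxy]-5-(propan-2-yl)cyclohex-2-en-1-one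
Conditions: Dess–Martin periodinane, CH2Cl2, rt
Reagents that add atoms: none
Why: Dess–Martin oxidation of the allylic alcohol gives the enone under near-neutral conditions; both C1 epimers converge and C6 is not epimerised.

Step 15
Reactants: 23 (4S,5R,6R)-4-[(tert-butyldimethylsilyl)oxy]-6-[(4-methoxybenzyl)oxy]-5-(propan-2-yl)cyclohex-2-en-1-one; 24 formaldehyde
Product: 25 (4S,5R,6R)-4-[(tert-butyldimethylsilyl)oxy]-2-(hydroxymethyl)-6-[(4-methoxybenzyl)oxy]-5-(propan-2-yl)cyclohex-2-en-1-one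
Conditions: 37% aq. HCHO, DMAP (0.5 equiv), THF, rt
Reagents that add atoms: none
Why: Morita–Baylis–Hillman reaction: DMAP adds to C3, the enolate undergoes aldol addition to formaldehyde at C2 and loss of DMAP restores the enone; no stereocentre is formed and the C4 silyl ether is not β to the enolate carbon.

Step 16
Reactants: 25 (4S,5R,6R)-4-[(tert-butyldimethylsilyl)oxy]-2-(hydroxymethyl)-6-[(4-methoxybenzyl)oxy]-5-(propan-2-yl)cyclohex-2-en-1-one
Product: 26 (4S,5S,6R)-4-hydroxy-2-(hydroxymethyl)-6-[(4-methoxybenzyl)oxy]-5-(propan-2-yl)cyclohex-2-en-1-one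
Conditions: HF·pyridine, pyridine/THF, 0 °C → rt
Reagents that add atoms: none
Why: Fluoride-mediated desilylation under buffered acidic conditions frees the C4 hydroxyl without base-induced elimination or epimerisation; the PMB ether is stable (5S is only a CIP priority change).

Step 17
Reactants: 26 (4S,5S,6R)-4-hydroxy-2-(hydroxymethyl)-6-[(4-methoxybenzyl)oxy]-5-(propan-2-yl)cyclohex-2-en-1-one; 27 tiglic acid ((E)-2-methylbut-2-enoic acid; two equivalents are incorporated)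
Product: 29 (4S,5S,6R)-6-[(4-methoxybenzyl)oxy]-4-{[(2E)-2-methylbut-2-enoyl]oxy}-2-({[(2E)-2-methylbut-2-enoyl]oxy}methyl)-5-(propan-2-yl)cyclohex-2-en-1-one, via mixed anhydride 28 (not isolated)
Conditions: 27 (5 equiv), 2,4,6-trichlorobenzoyl chloride, Et3N, toluene, rt; then 26, DMAP, toluene, rt → 40 °C
Reagents that add atoms: tiglic acid (the second equivalent of 27), C/C=C(\C)C(=O)O
Why: Yamaguchi esterification: the DMAP-activated mixed anhydride acylates both the primary C7 and the hindered secondary C4 hydroxyl (one tigloyl group each), and the E geometry holds because tiglate is the thermodynamically favoured isomer.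

Step 18
Reactants: 29 (4S,5S,6R)-6-[(4-methoxybenzyl)oxy]-4-{[(2E)-2-methylbut-2-enoyl]oxy}-2-({[(2E)-2-methylbut-2-enoyl]oxy}methyl)-5-(propan-2-yl)cyclohex-2-en-1-one
Product: 30 (4S,5R,6R)-6-hydroxy-4-{[(2E)-2-methylbut-2-enoyl]oxy}-2-({[(2E)-2-methylbut-2-enoyl]oxy}methyl)-5-(propan-2-yl)cyclohex-2-en-1-one (CNP0326914.1)
Conditions: DDQ, CH2Cl2/pH 7 buffer (10:1), 0 °C → rt
Reagents that add atoms: none
Why: Oxidative PMB ether cleavage: DDQ oxidation at the benzylic position and hydrolysis of the hemiacetal release the C6 hydroxyl under neutral conditions that leave both tiglates, the enone and all three stereocentres intact.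

**Compound list**
1 | (Z)-but-2-ene-1,4-diol | OC/C=C\CO | starting material
2 | 4-methoxybenzyl chloride | COc1ccc(CCl)cc1 | starting material
3 | (Z)-1,4-bis[(4-methoxybenzyl)oxy]but-2-ene | COc1ccc(COC/C=C\COCc2ccc(OC)cc2)cc1 | intermediate
4 | 3,5-bis{[(4-methoxybenzyl)oxy]methyl}-1,2,4-trioxolane (ozonide, not isolated) | COc1ccc(COCC2OOC(COCc3ccc(OC)cc3)O2)cc1 | intermediate
5 | 2-[(4-methoxybenzyl)oxy]acetaldehyde | COc1ccc(COCC=O)cc1 | intermediate
6 | (R)-4-benzyl-1,3-oxazolidin-2-one | O=C1N[C@H](Cc2ccccc2)CO1 | starting material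
7 | 3-methylbutanoyl chloride | CC(C)CC(Cl)=O | starting material
8 | N-lithio-(R)-4-benzyl-1,3-oxazolidin-2-one (not isolated) | [Li]N1[C@H](Cc2ccccc2)COC1=O | intermediate
9 | (R)-4-benzyl-3-(3-methylbutanoyl)-1,3-oxazolidin-2-one | CC(C)CC(=O)N1[C@H](Cc2ccccc2)COC1=O | intermediate
10 | (R)-4-benzyl-3-[(1Z)-1-[(dibutylboranyl)oxy]-3-methylbut-1-en-1-yl]-1,3-oxazolidin-2-one (not isolated) | CC(C)/C=C(\OB(CCCC)CCCC)N1[C@H](Cc2ccccc2)COC1=O | intermediate
11 | O-dibutylboranyl aldolate of 12 (not isolated) | O=C(N1[C@H](Cc2ccccc2)COC1=O)[C@H](C(C)C)[C@@H](OB(CCCC)CCCC)COCc1ccc(OC)cc1 | intermediate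
12 | (4R)-4-benzyl-3-[(2R,3R)-3-hydroxy-4-[(4-methoxybenzyl)oxy]-2-(propan-2-yl)butanoyl]-1,3-oxazolidin-2-one | O=C(N1[C@H](Cc2ccccc2)COC1=O)[C@H](C(C)C)[C@@H](O)COCc1ccc(OC)cc1 | intermediate
13 | (2R,3R)-3-hydroxy-N-methoxy-4-[(4-methoxybenzyl)oxy]-N-methyl-2-(propan-2-yl)butanamide | CON(C)C(=O)[C@H](C(C)C)[C@@H](O)COCc1ccc(OC)cc1 | intermediate
14 | vinylmagnesium bromide | C=C[Mg]Br | starting material
15 | (4R,5R)-5-hydroxy-6-[(4-methoxybenzyl)oxy]-4-(propan-2-yl)hex-1-en-3-one | C=CC(=O)[C@H](C(C)C)[C@@H](O)COCc1ccc(OC)cc1 | intermediate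
16 | (2R,3S,4S)-1-[(4-methoxybenzyl)oxy]-3-(propan-2-yl)hex-5-ene-2,4-diol | C=C[C@H](O)[C@H](C(C)C)[C@@H](O)COCc1ccc(OC)cc1 | intermediate
17 | (3S,4S)-4-[(4R)-2-(4-methoxyphenyl)-1,3-dioxolan-4-yl]-5-methylhex-1-en-3-ol (acetal carbon epimers) | C=C[C@H](O)[C@H](C(C)C)[C@@H]1COC(c2ccc(OC)cc2)O1 | intermediate
18 | tert-butyl{[(3S,4R)-4-[(4R)-2-(4-methoxyphenyl)-1,3-dioxolan-4-yl]-5-methylhex-1-en-3-yl]oxy}dimethylsilane | C=C[C@H](O[Si](C)(C)C(C)(C)C)[C@H](C(C)C)[C@@H]1COC(c2ccc(OC)cc2)O1 | intermediate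
19 | (2R,3R,4S)-4-[(tert-butyldimethylsilyl)oxy]-2-[(4-methoxybenzyl)oxy]-3-(propan-2-yl)hex-5-en-1-ol | C=C[C@H](O[Si](C)(C)C(C)(C)C)[C@H](C(C)C)[C@@H](OCc1ccc(OC)cc1)CO | intermediate
20 | (2R,3R,4S)-4-[(tert-butyldimethylsilyl)oxy]-2-[(4-methoxybenzyl)oxy]-3-(propan-2-yl)hex-5-enal | C=C[C@H](O[Si](C)(C)C(C)(C)C)[C@H](C(C)C)[C@@H](OCc1ccc(OC)cc1)C=O | intermediate
21 | (3RS,4R,5R,6S)-6-[(tert-butyldimethylsilyl)oxy]-4-[(4-methoxybenzyl)oxy]-5-(propan-2-yl)octa-1,7-dien-3-ol | C=C[C@H](O[Si](C)(C)C(C)(C)C)[C@H](C(C)C)[C@@H](OCc1ccc(OC)cc1)C(O)C=C | intermediate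
22 | (1RS,4S,5R,6R)-4-[(tert-butyldimethylsilyl)oxy]-6-[(4-methoxybenzyl)oxy]-5-(propan-2-yl)cyclohex-2-en-1-ol | C1=C[C@H](O[Si](C)(C)C(C)(C)C)[C@H](C(C)C)[C@@H](OCc2ccc(OC)cc2)C1O | intermediate
23 | (4S,5R,6R)-4-[(tert-butyldimethylsilyl)oxy]-6-[(4-methoxybenzyl)oxy]-5-(propan-2-yl)cyclohex-2-en-1-one | C1=C[C@H](O[Si](C)(C)C(C)(C)C)[C@H](C(C)C)[C@@H](OCc2ccc(OC)cc2)C1=O | intermediate
24 | formaldehyde | C=O | starting material
25 | (4S,5R,6R)-4-[(tert-butyldimethylsilyl)oxy]-2-(hydroxymethyl)-6-[(4-methoxybenzyl)oxy]-5-(propan-2-yl)cyclohex-2-en-1-one | OCC1=C[C@H](O[Si](C)(C)C(C)(C)C)[C@H](C(C)C)[C@@H](OCc2ccc(OC)cc2)C1=O | intermediate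
26 | (4S,5S,6R)-4-hydroxy-2-(hydroxymethyl)-6-[(4-methoxybenzyl)oxy]-5-(propan-2-yl)cyclohex-2-en-1-one | OCC1=C[C@H](O)[C@H](C(C)C)[C@@H](OCc2ccc(OC)cc2)C1=O | intermediate
27 | tiglic acid, (E)-2-methylbut-2-enoic acid | C/C=C(\C)C(=O)O | starting material
28 | (E)-2-methylbut-2-enoic 2,4,6-trichlorobenzoic anhydride (not isolated) | C/C=C(\C)C(=O)OC(=O)c1c(Cl)cc(Cl)cc1Cl | intermediate
29 | (4S,5S,6R)-6-[(4-methoxybenzyl)oxy]-4-{[(2E)-2-methylbut-2-enoyl]oxy}-2-({[(2E)-2-methylbut-2-enoyl]oxy}methyl)-5-(propan-2-yl)cyclohex-2-en-1-one | C/C=C(\C)C(=O)OCC1=C[C@H](OC(=O)/C(C)=C/C)[C@H](C(C)C)[C@@H](OCc2ccc(OC)cc2)C1=O | intermediate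
30 | (4S,5R,6R)-6-hydroxy-4-{[(2E)-2-methylbut-2-enoyl]oxy}-2-({[(2E)-2-methylbut-2-enoyl]oxy}methyl)-5-(propan-2-yl)cyclohex-2-en-1-one | C/C=C(\C)C(=O)OCC1=C[C@H](OC(=O)/C(C)=C/C)[C@H](C(C)C)[C@@H](O)C1=O | target

**Totals and risks**
Total step count: 18. Longest linear sequence: 17 steps (steps 1, 2 and 4–18, from 1 to 30).

Three steps most likely to fail:

Step 5 (AlMe3 transamination of the α-isopropyl imide; risk: sluggish reaction or opening of the oxazolidinone ring). The fallback sets out from 12: LiOH/H2O2 in THF/H2O at 0 °C cleaves the auxiliary to (2R,3R)-3-hydroxy-4-[(4-methoxybenzyl)oxy]-2-(propan-2-yl)butanoic acid F1, and carbodiimide coupling of this acid with MeNHOMe·HCl (EDC·HCl, HOBt, N-methylmorpholine, CH2Cl2) comes back to the route at 13.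

Step 6 (β-hydroxy vinyl ketone; risk: conjugate addition of the released amine, oxa-Michael closure or polymerisation). The fallback sets out from 13 and uses an alkyne as a masked vinyl group. LiC≡CSiMe3 (from trimethylsilylacetylene and n-BuLi, THF, −78 °C) gives (4R,5R)-5-hydroxy-6-[(4-methoxybenzyl)oxy]-4-(propan-2-yl)-1-(trimethylsilyl)hex-1-yn-3-one F2. Me4NBH(OAc)3 in MeCN/AcOH reduces it to the anti diol (2R,3S,4R)-1-[(4-methoxybenzyl)oxy]-3-(propan-2-yl)-6-(trimethylsilyl)hex-5-yne-2,4-diol F3 (same spatial arrangement as 16; 4R is a CIP priority change). K2CO3/MeOH removes the silyl group to give (2R,3S,4R)-1-[(4-methoxybenzyl)oxy]-3-(propan-2-yl)hex-5-yne-2,4-diol F4. Semihydrogenation (H2, Pd/CaCO3 poisoned with Pb(OAc)2, quinoline, EtOAc) comes back to the route at 16.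

Step 15 (Morita–Baylis–Hillman hydroxymethylation of a hindered, base-sensitive enone; risk: no turnover or C6 epimerisation). The fallback sets out from 23: I2/pyridine in CH2Cl2 gives (4R,5R,6R)-4-[(tert-butyldimethylsilyl)oxy]-2-iodo-6-[(4-methoxybenzyl)oxy]-5-(propan-2-yl)cyclohex-2-en-1-one F5 (4R only because iodine changes the CIP priorities), and Stille coupling with Bu3SnCH2OH (Pd(PPh3)4, dioxane, 80 °C) comes back to the route at 25.

**Further compounds**
F1 | step 5 | (2R,3R)-3-hydroxy-4-[(4-methoxybenzyl)oxy]-2-(propan-2-yl)butanoic acid | OC(=O)[C@H](C(C)C)[C@@H](O)COCc1ccc(OC)cc1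
F2 | step 6 | (4R,5R)-5-hydroxy-6-[(4-methoxybenzyl)oxy]-4-(propan-2-yl)-1-(trimethylsilyl)hex-1-yn-3-one | C[Si](C)(C)C#CC(=O)[C@H](C(C)C)[C@@H](O)COCc1ccc(OC)cc1
F3 | step 6 | (2R,3S,4R)-1-[(4-methoxybenzyl)oxy]-3-(propan-2-yl)-6-(trimethylsilyl)hex-5-yne-2,4-diol | C[Si](C)(C)C#C[C@H](O)[C@H](C(C)C)[C@@H](O)COCc1ccc(OC)cc1
F4 | step 6 | (2R,3S,4R)-1-[(4-methoxybenzyl)oxy]-3-(propan-2-yl)hex-5-yne-2,4-diol | C#C[C@H](O)[C@H](C(C)C)[C@@H](O)COCc1ccc(OC)cc1
F5 | step 15 | (4R,5R,6R)-4-[(tert-butyldimethylsilyl)oxy]-2-iodo-6-[(4-methoxybenzyl)oxy]-5-(propan-2-yl)cyclohex-2-en-1-one | IC1=C[C@H](O[Si](C)(C)C(C)(C)C)[C@H](C(C)C)[C@@H](OCc2ccc(OC)cc2)C1=O
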